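The earlier runs and the new flask are simulated for substances that don't exist, noise included.

The partner was the limiting reagent of the south-west flask, at 70.0% of the starting material charged. Its precatalyst charge is 0.200% of that charge, so I read the free starting material a as one minus product, and the partner left b as 70.0% minus product, both as fractions of the starting material charged.

| setting | south-west | north-east | flask |
|---|---|---|---|
| starting material | 43 mM (fed, over 0.80 s) | 43 mM (fed, over 0.80 s) | 43 mM (fed, over 0.80 s) |
| partner | 30.1 mM | 30.1 mM | 30.1 mM |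
| precatalyst | 86 µM | 43 µM | 86 µM |
| remark | the very flask that is asked about, followed so far | run made earlier |  |
| time |  |  | 2.0 min |

| run | time / s | starting material / % | catalyst intermediate C / % | catalyst intermediate A / % | catalyst intermediate B / % | product / % | catalyst intermediate D / % |
|---|---|---|---|---|---|---|---|
| south-west | 10.0 | 87.4 | 0 | 0.6 | 0 | 11.1 | 0 |
| south-west | 20.0 | 76.2 | 0.2 | 0.4 | 0 | 23.5 | 0 |
| south-west | 30.0 | 67.5 | 2.3 | 0 | 0.2 | 32.9 | 0 |
| south-west | 40.0 | 62.4 | 1.3 | 0 | 1.5 | 38.4 | 0.4 |
| south-west | 50.0 | 58.0 | 0 | 0 | 1.5 | 43.7 | 0 |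
| south-west | 60.0 | 52.7 | 0 | 1.7 | 0.3 | 45.8 | 0.9 |
| north-east | 10.0 | 91.7 | 0 | 0.9 | 0.7 | 6.1 | 0 |
| north-east | 15.0 | 88.7 | 0.1 | 0 | 0.1 | 10.7 | 0 |
| north-east | 25.0 | 82.0 | 1.8 | 0 | 0 | 17.7 | 0.5 |
| north-east | 40.0 | 72.4 | 0 | 0.6 | 0 | 24.5 | 0 |
| north-east | 80.0 | 59.8 | 0.8 | 0.5 | 0 | 39.5 | 0 |
| north-east | 120 | 50.2 | 0 | 1.4 | 0 | 48.3 | 0 |

(readings scatter by 1 percentage point)

- the species that holds most of what was charged as starting material, at 2.0 min (catalyst intermediate C / starting material / catalyst intermediate A / catalyst intermediate D / product / catalyst intermediate B)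
- the largest share itself, whichever of these holds it, in percent of the starting material charged

- the analysis behind the earlier runs scatters by 1 percentage point, standard deviation

The difference a − b stays at 0.300, so if the rate goes as a times b, ln(a/b) rises in a straight line. This replaces the curve by one mean slope. In the south-west run, ln(a/b) went from 0.498 at 20.0 s to 0.806 at 60.0 s, which gives the climb, the slope of ln(a/b) in time, of 0.00771 s⁻¹. The north-east run, with half the precatalyst, climbed 0.00426 s⁻¹ from its start to 120 s, about half as fast, though this reading spans a longer window.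

Carrying the south-west climb on to 2.0 min brings ln(a/b) to 1.27, so I reckoned product at 58.3%.

The forecast said product at 59%, 0.70 percentage points above my figure, holding that “The order in catalyst is therefore close to one”.

The flask gave product at 59.6%, with 15% of the partner's own charge left.

    starting material + free catalyst ⇌ catalyst intermediate A (K = 70.0 L mol⁻¹, k = 3400 L mol⁻¹ s⁻¹)
    catalyst intermediate B ⇌ by-product + catalyst intermediate C (K = 0.0540 M, k = 4300 s⁻¹)
    catalyst intermediate C → catalyst intermediate D (k = 21.0 s⁻¹)
    partner + precatalyst → free catalyst + spent reagent (k = 7.30 L mol⁻¹ s⁻¹)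
    partner + catalyst intermediate A ⇌ catalyst intermediate B (K = 6.70 L mol⁻¹, k = 3800 L mol⁻¹ s⁻¹)
    catalyst intermediate D → free catalyst + product (k = 97.0 s⁻¹)

In this flask, from 47.1% product at 1.00 min to that share, the climb was 0.00864 s⁻¹, where I had carried on the 0.00771 s⁻¹ read from scattered readings, and my product stood 1.3 points low.

For the neighbour flask with 0.034 mM of precatalyst, I scaled the north-east climb to 0.00337 s⁻¹, which gives product at 43.7%. That flask gave 43.5%, and starting material held the most.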